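The route rests on opening the guaiacyl-bearing oxolane ring (C3a, C4, O5, C6, C6a) at C3a–C4 and O5–C6: the chain C3–C3a(OH)–C6a–C6 that is left is L-malic acid. The precursor is its pivalaldehyde-acetal (dioxolanone) ester 4, which looks nothing like a lignan. In one operation its enolate adds to silylated vanillin trans to the tert-butyl group (quaternary carbinol C3a with retention, C4 by a closed transition state), the aldolate lactonises onto the side-chain ester (O5–C6, with C6 still a carbonyl) and the liberated methoxide strips off the acetal. A second aldol–lactonisation with veratraldehyde closes the veratryl ring; both lactone carbonyls are then reduced to CH2 with the ring C–O bonds intact.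

Key step: step 4

Remark: locants follow the furo[3,4-c]furan numbering of the target (C1 veratryl CH, O2, C3 CH2, C3a C–OH, C4 guaiacyl CH, O5, C6 CH2, C6a CH).

Step 1
Reactants: 1 L-malic acid; 2 pivalaldehyde
Product: 3 (2S,5S)-2-tert-butyl-5-(carboxymethyl)-1,3-dioxolan-4-one
Conditions: TsOH·H2O (cat.), H2SO4 (cat.), pentane, reflux (Dean–Stark); recrystallisation
Reagents that add atoms: none
Why: Acid-catalysed acetalisation of the α-hydroxy acid unit (dioxolanone formation for self-regeneration of stereocentres) should give mainly the cis acetal, whose new acetal centre (2S) is set under thermodynamic control and purified by crystallisation.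

Step 2
Reactants: 3 (2S,5S)-2-tert-butyl-5-(carboxymethyl)-1,3-dioxolan-4-one
Product: 4 methyl 2-[(2S,4S)-2-tert-butyl-5-oxo-1,3-dioxolan-4-yl]acetate
Conditions: MeI, KHCO3, DMF, rt
Reagents that add atoms: iodomethane, CI
Why: SN2 O-alkylation of the carboxylate (esterification) under bicarbonate, which is too weak to enolise or open the acylal, so no stereocentre is touched.

Step 3
Reactants: 5 vanillin
Product: 6 3-methoxy-4-(triisopropylsilyloxy)benzaldehyde
Conditions: TIPSCl, imidazole, DMF, rt
Reagents that add atoms: triisopropylsilyl chloride, CC(C)[Si](Cl)(C(C)C)C(C)C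
Why: Silylation of the phenol; the TIPS ether is chosen because it should survive alkoxide, amide bases, DIBAL-H and BF3 at low temperature and leave under neutral fluoride conditions at the end.

Step 4
Reactants: 4 methyl 2-[(2S,4S)-2-tert-butyl-5-oxo-1,3-dioxolan-4-yl]acetate; 6 3-methoxy-4-(triisopropylsilyloxy)benzaldehyde
Product: 9 methyl (2R,3R)-3-hydroxy-2-[3-methoxy-4-(triisopropylsilyloxy)phenyl]-5-oxooxolane-3-carboxylate, via aldol adduct 7 (not isolated), via spiro lactone 8 (not isolated)
Conditions: LiHMDS (1.05 equiv), THF, −78 °C; then 6, −78 → 0 °C; aq. NH4Cl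
Reagents that add atoms: none
Why: LiHMDS removes the ring C–H of 4 (flanked by the ring oxygen and the acylal carbonyl, so more acidic and less hindered than the side-chain CH2) to give a planar lithium enolate that keeps only the acetal stereocentre, and this adds to aldehyde 6 in an aldol reaction of the self-regeneration-of-stereocentres type. The quaternary carbinol carbon (C3a) is set by attack on the enolate face trans to the tert-butyl group, so the aryl carbinol unit takes the place of the original hydrogen of L-malic acid with retention; the benzylic carbon (C4) is set by a closed Zimmerman–Traxler transition state in which the O–Li group is cis to the CH2CO2Me arm and the aryl group is equatorial, which places the aryl group cis to the ring oxygen and not to the larger acyl carbon. The lithium aldolate 7 closes the oxolanone ring by 5-exo-trig acyl substitution on the side-chain methyl ester (lactonisation, O5–C6 bond with C6 as carbonyl), which needs no facial match because the ester arm is acyclic. The expelled lithium methoxide then opens the activated acylal carbonyl of 8, pivalaldehyde is lost from the hemiacetal alkoxide, and the tertiary alkoxide and methyl ester of 9 are unveiled in the same flask. The step needs regioselective enolisation (secured by the dioxolanone), facial selectivity (tert-butyl group) and simple diastereoselectivity at the benzylic carbon, the last being the least secure; the closest known reaction types are the aldol–lactonisation of dioxolanone enolates and the interrupted Stobbe condensation.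

Step 5
Reactants: 9 methyl (2R,3R)-3-hydroxy-2-[3-methoxy-4-(triisopropylsilyloxy)phenyl]-5-oxooxolane-3-carboxylate; 10 veratraldehyde
Product: 12 (3R,3aR,6S,6aR)-6-(3,4-dimethoxyphenyl)-3a-hydroxy-3-[3-methoxy-4-(triisopropylsilyloxy)phenyl]tetrahydrofuro[3,4-c]furan-1,4-dione, via aldol adduct 11 (not isolated)
Conditions: LDA (2.2 equiv), THF, −78 → −40 °C; then 10, −78 → −10 °C; aq. NH4Cl
Reagents that add atoms: none
Why: Two equivalents of LDA should give the chelated alkoxide–lactone enolate dianion (Fráter–Seebach type), which adds to 10 anti to the O–Li group and to the neighbouring aryl group, so the new side chain (C6a) is cis to the methyl ester and the aldolate lactonises onto it (5-exo-trig) to the cis-fused bislactone; the benzylic carbon (C1 of the target) is fixed during this closure, the aldol being reversible and the exo-aryl aldolate (aryl cis to the small bridgehead hydrogen, on the convex face) expected to close faster.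

Step 6
Reactants: 12 (3R,3aR,6S,6aR)-6-(3,4-dimethoxyphenyl)-3a-hydroxy-3-[3-methoxy-4-(triisopropylsilyloxy)phenyl]tetrahydrofuro[3,4-c]furan-1,4-dione
Product: 13 (3R,3aR,6S,6aR)-6-(3,4-dimethoxyphenyl)-3-[3-methoxy-4-(triisopropylsilyloxy)phenyl]tetrahydro-1H,3H-furo[3,4-c]furan-1,3a,4-triol (bis-lactol, anomer mixture)
Conditions: DIBAL-H (5 equiv), CH2Cl2, −78 °C; Rochelle salt
Reagents that add atoms: none
Why: Partial reduction of lactones to lactols: at −78 °C each carbonyl should take up one hydride and the tetrahedral aluminium hemiacetals persist until work-up, so both ring C–O bonds stay closed; the anomeric centres are of no consequence.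

Step 7
Reactants: 13 bis-lactol (anomer mixture)
Product: 14 (1S,3aS,4R,6aR)-1-(3,4-dimethoxyphenyl)-4-[3-methoxy-4-(triisopropylsilyloxy)phenyl]tetrahydro-1H,3H-furo[3,4-c]furan-3a-ol
Conditions: Et3SiH, BF3·OEt2, CH2Cl2, −78 → −40 °C
Reagents that add atoms: none
Why: Reductive deoxygenation of lactols (ionic hydrogenation): BF3 ionises each hemiacetal to a cyclic oxocarbenium ion that is trapped by Et3SiH, which at −78 °C should be much faster than ionisation of the benzylic ethers or of the tertiary alcohol; no stereocentre is formed.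

Step 8
Reactants: 14 (1S,3aS,4R,6aR)-1-(3,4-dimethoxyphenyl)-4-[3-methoxy-4-(triisopropylsilyloxy)phenyl]tetrahydro-1H,3H-furo[3,4-c]furan-3a-ol
Product: 15 (1S,3aS,4R,6aR)-1-(3,4-dimethoxyphenyl)-4-(4-hydroxy-3-methoxyphenyl)tetrahydro-1H,3H-furo[3,4-c]furan-3a-ol (target)
Conditions: TBAF, THF, 0 °C; aq. NH4Cl
Reagents that add atoms: none
Why: Fluoride-mediated cleavage of the aryl silyl ether under non-acidic conditions, which should leave the acid-sensitive benzylic ethers of the furofuran and all four stereocentres unchanged.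

Compound list
1 | L-malic acid, (S)-2-hydroxybutanedioic acid | O[C@@H](CC(=O)O)C(=O)O | starting material
2 | pivalaldehyde | CC(C)(C)C=O | starting material
3 | (2S,5S)-2-tert-butyl-5-(carboxymethyl)-1,3-dioxolan-4-one (cis acetal) | CC(C)(C)[C@H]1O[C@@H](CC(=O)O)C(=O)O1 | intermediate
4 | methyl 2-[(2S,4S)-2-tert-butyl-5-oxo-1,3-dioxolan-4-yl]acetate | CC(C)(C)[C@H]1O[C@@H](CC(=O)OC)C(=O)O1 | intermediate
5 | vanillin | COc1cc(C=O)ccc1O | starting material
6 | 3-methoxy-4-(triisopropylsilyloxy)benzaldehyde | COc1cc(C=O)ccc1O[Si](C(C)C)(C(C)C)C(C)C | intermediate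
7 | methyl 2-[(2S,4R)-2-tert-butyl-4-{(R)-hydroxy[3-methoxy-4-(triisopropylsilyloxy)phenyl]methyl}-5-oxo-1,3-dioxolan-4-yl]acetate (aldol adduct) | CC(C)(C)[C@H]1O[C@](CC(=O)OC)([C@H](O)c2ccc(O[Si](C(C)C)(C(C)C)C(C)C)c(OC)c2)C(=O)O1 | intermediate (not isolated)
8 | (2S,5R,6R)-2-tert-butyl-6-[3-methoxy-4-(triisopropylsilyloxy)phenyl]-1,3,7-trioxaspiro[4.4]nonane-4,8-dione (spiro lactone) | CC(C)(C)[C@H]1O[C@@]2(CC(=O)O[C@@H]2c3ccc(O[Si](C(C)C)(C(C)C)C(C)C)c(OC)c3)C(=O)O1 | intermediate (not isolated)
9 | methyl (2R,3R)-3-hydroxy-2-[3-methoxy-4-(triisopropylsilyloxy)phenyl]-5-oxooxolane-3-carboxylate | COC(=O)[C@@]1(O)CC(=O)O[C@@H]1c1ccc(O[Si](C(C)C)(C(C)C)C(C)C)c(OC)c1 | intermediate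
10 | veratraldehyde (3,4-dimethoxybenzaldehyde) | COc1ccc(C=O)cc1OC | starting material
11 | methyl (2R,3R,4R)-4-[(S)-(3,4-dimethoxyphenyl)(hydroxy)methyl]-3-hydroxy-2-[3-methoxy-4-(triisopropylsilyloxy)phenyl]-5-oxooxolane-3-carboxylate (aldol adduct) | COC(=O)[C@@]1(O)[C@@H]([C@H](O)c2ccc(OC)c(OC)c2)C(=O)O[C@@H]1c1ccc(O[Si](C(C)C)(C(C)C)C(C)C)c(OC)c1 | intermediate (not isolated)
12 | (3R,3aR,6S,6aR)-6-(3,4-dimethoxyphenyl)-3a-hydroxy-3-[3-methoxy-4-(triisopropylsilyloxy)phenyl]tetrahydrofuro[3,4-c]furan-1,4-dione (cis-fused bislactone, both aryl groups exo) | COc1cc([C@H]2OC(=O)[C@@H]3[C@@H](c4ccc(OC)c(OC)c4)OC(=O)[C@]23O)ccc1O[Si](C(C)C)(C(C)C)C(C)C | intermediate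
13 | (3R,3aR,6S,6aR)-6-(3,4-dimethoxyphenyl)-3-[3-methoxy-4-(triisopropylsilyloxy)phenyl]tetrahydro-1H,3H-furo[3,4-c]furan-1,3a,4-triol (bis-lactol, anomer mixture) | COc1cc([C@H]2OC(O)[C@@H]3[C@@H](c4ccc(OC)c(OC)c4)OC(O)[C@]23O)ccc1O[Si](C(C)C)(C(C)C)C(C)C | intermediate
14 | (1S,3aS,4R,6aR)-1-(3,4-dimethoxyphenyl)-4-[3-methoxy-4-(triisopropylsilyloxy)phenyl]tetrahydro-1H,3H-furo[3,4-c]furan-3a-ol | COc1cc([C@H]2OC[C@@H]3[C@@H](c4ccc(OC)c(OC)c4)OC[C@]23O)ccc1O[Si](C(C)C)(C(C)C)C(C)C | intermediate
15 | (1S,3aS,4R,6aR)-1-(3,4-dimethoxyphenyl)-4-(4-hydroxy-3-methoxyphenyl)tetrahydro-1H,3H-furo[3,4-c]furan-3a-ol | COc1cc([C@H]2OC[C@@H]3[C@@H](c4ccc(OC)c(OC)c4)OC[C@]23O)ccc1O | target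

Total step count: 8. Longest linear sequence: 7 (steps 1, 2, 4, 5, 6, 7, 8).

Steps most likely to fail

Step 5. The aldol may show poor facial discrimination at the benzylic carbinol carbon, so that closure through the endo-aryl aldolate competes. The lactonisation onto the hindered ester may also stall, so that retro-aldol returns 9. Fallback: setting out from 9, the same dianion is C-acylated with N-methoxy-N-methyl-3,4-dimethoxybenzamide (Claisen-type acylation, anti to the O–Li group) to give the β-keto lactone F1. Chelation-controlled reduction of the aryl ketone with Zn(BH4)2 (zinc bridging the ketone and lactone carbonyls, hydride anti to the ring substituent) should give the syn alcohol 11. With catalytic DBU this closes onto the methyl ester, and the route is rejoined at 12.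

Step 4. The cascade may stop part-way, with aldolate 7 or spiro lactone 8 surviving, because lactonisation or the methoxide relay is slow at temperatures the enolate tolerates. The enolate may also self-condense on warming. Fallback: setting out from acid 3, its dianion (LiHMDS, 2.1 equiv, the carboxylate shielding the side chain) is added to 6 to give the hydroxy acid F2. This is lactonised with a carbodiimide (EDC, DMAP) to 8, and brief methanolysis (NaOMe cat., MeOH, 0 °C) removes the acetal and rejoins the route at 9.

Step 7. Lewis-acid ionisation of the electron-rich benzylic C–O bonds may cause epimerisation at C1 or C4 or reductive ring opening. The oxocarbenium ions may also eliminate to enol ethers. Fallback: setting out from 13, NaBH4 reduction of the ring-opened hydroxy aldehyde forms gives the pentaol F3. Selective sulfonylation of its two primary hydroxyls (MsCl, pyridine, 0 °C) gives the bis-mesylate F4. On warming this should close both rings by 5-exo-tet displacement by the benzylic hydroxyls, with retention at the benzylic carbons, and rejoin the route at 14.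

Further compounds
F1 | step 5 | methyl (2R,3R,4S)-4-(3,4-dimethoxybenzoyl)-3-hydroxy-2-[3-methoxy-4-(triisopropylsilyloxy)phenyl]-5-oxooxolane-3-carboxylate | COC(=O)[C@@]1(O)[C@@H](C(=O)c2ccc(OC)c(OC)c2)C(=O)O[C@@H]1c1ccc(O[Si](C(C)C)(C(C)C)C(C)C)c(OC)c1
F2 | step 4 | 2-[(2S,4R)-2-tert-butyl-4-{(R)-hydroxy[3-methoxy-4-(triisopropylsilyloxy)phenyl]methyl}-5-oxo-1,3-dioxolan-4-yl]acetic acid | CC(C)(C)[C@H]1O[C@](CC(=O)O)([C@H](O)c2ccc(O[Si](C(C)C)(C(C)C)C(C)C)c(OC)c2)C(=O)O1
F3 | step 7 | (1R,2S,3R,4S)-4-(3,4-dimethoxyphenyl)-2,3-bis(hydroxymethyl)-1-[3-methoxy-4-(triisopropylsilyloxy)phenyl]butane-1,2,4-triol | COc1cc(ccc1O[Si](C(C)C)(C(C)C)C(C)C)[C@@H](O)[C@@](O)(CO)[C@H](CO)[C@H](O)c1ccc(OC)c(OC)c1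
F4 | step 7 | bis(methanesulfonate) of the two primary hydroxyls of F3 | COc1cc(ccc1O[Si](C(C)C)(C(C)C)C(C)C)[C@@H](O)[C@@](O)(COS(C)(=O)=O)[C@H](COS(C)(=O)=O)[C@H](O)c1ccc(OC)c(OC)c1
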